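**Retrosynthetic overview**
- The target is the (2R)-flavanone (the [C@H] centre in the given SMILES works out as R). Its pyranone ring (C2–O1 bond) and its chromene ring (O–CMe2 bond) are both opened at once, leading back to the acyclic 2',4',4-trihydroxy-3,5-diprenylchalcone.
- The chalcone is cut at Cα=Cβ (Claisen–Schmidt) into 2,4-dihydroxyacetophenone and 4-hydroxy-3,5-diprenylbenzaldehyde.
- The aldehyde comes from double ortho C-prenylation of 4-hydroxybenzaldehyde with prenyl bromide.
- Ring order: both benzene rings are bought; the chromene ring and then the pyranone ring (with the C2 stereocentre) are closed in one flask in the last step, without protecting groups.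

Compounds are numbered in the order they appear in the forward route.

The facial sense of the chiral phosphoric acid in step 3 has no direct precedent on this substrate; the TRIP enantiomer is chosen to deliver the 2R product, as checked on the first run (chiral HPLC, CD).

**Step 1**
Reactants: 1 4-hydroxybenzaldehyde; 2 prenyl bromide (1-bromo-3-methylbut-2-ene, 2.4 equiv)
Product: 4 diprenyl aldehyde (4-hydroxy-3,5-bis(3-methylbut-2-en-1-yl)benzaldehyde), via monoprenyl aldehyde 3 (not isolated)
Conditions: KOH (2.5 equiv, 10% aq), 0 °C to rt, 24 h; then HCl to pH 3; chromatography (expect 20–30%; recovered 3 is resubmitted)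
Reagents that add atoms: none
Why: In water the hydrogen-bonded phenoxide of 1 reacts through carbon with the soft allylic bromide (phenoxide C-alkylation) at the only activated free positions, the two carbons ortho to oxygen, first to 3 and then to 4; no stereocentre is formed.

**Step 2**
Reactants: 4 diprenyl aldehyde; 5 2,4-dihydroxyacetophenone
Product: 7 diprenyl chalcone ((E)-1-(2,4-dihydroxyphenyl)-3-[4-hydroxy-3,5-bis(3-methylbut-2-en-1-yl)phenyl]prop-2-en-1-one), via aldol adduct 6 (not isolated)
Conditions: KOH (60% aq, 20 equiv), EtOH, rt, 72 h, Ar; then 2 M HCl, 0 °C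
Reagents that add atoms: none
Why: Claisen–Schmidt condensation: the enolate of 5 adds to the non-enolisable aldehyde 4 and aldol 6 dehydrates by E1cB to the conjugated E-enone, while the strongly basic medium keeps the chalcone open as its 2'-phenoxide and leaves the prenyl groups untouched; no stereocentre is formed.

**Step 3**
Reactants: 7 diprenyl chalcone
Product: 10 ent-abyssinone III ((2R)-7-hydroxy-2-[2,2-dimethyl-8-(3-methylbut-2-en-1-yl)-2H-chromen-6-yl]-2,3-dihydro-4H-chromen-4-one), via o-quinone methide 8 (not isolated), via chromene chalcone 9 (not isolated)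
Conditions: DDQ (1.05 equiv), PhMe, 60 °C, 2 h; then TRIP (10 mol%, the enantiomer that gives the 2R product), 4 Å MS, 40 °C, 48 h, same flask; stop at about 90% conversion; filter, silica (no basic work-up)
Reagents that add atoms: none
Why: Proposed new method: DDQ removes hydride from the benzylic-allylic CH2 of one of the two equivalent prenyl groups next to the free phenol to give o-quinone methide 8, which closes by oxa-6π electrocyclisation to the 2,2-dimethylchromene 9 (the known DDQ chromenylation of o-prenylphenols); the chiral phosphoric acid, which tolerates DDQ and its hydroquinone, then holds the enone C=O with its P–OH and the 2'-OH with its P=O and delivers the phenol oxygen to one face of the β-carbon (made more cationic by the para chromene oxygen) in a 6-endo oxa-Michael addition that sets C2 as R; the closest known reaction types are the phosphoric-acid-catalysed enantioselective aza-Michael cyclisation of 2'-aminochalcones to 2-aryl-2,3-dihydroquinolin-4-ones and the cinchona-thiourea-catalysed cyclisation of 2'-hydroxychalcones to flavanones.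

**Compound list**
1 | 4-hydroxybenzaldehyde | O=Cc1ccc(O)cc1 | starting material
2 | prenyl bromide (1-bromo-3-methylbut-2-ene) | CC(C)=CCBr | starting material
3 | 4-hydroxy-3-(3-methylbut-2-en-1-yl)benzaldehyde (monoprenyl aldehyde, not isolated) | CC(C)=CCc1cc(C=O)ccc1O | intermediate
4 | 4-hydroxy-3,5-bis(3-methylbut-2-en-1-yl)benzaldehyde | CC(C)=CCc1cc(C=O)cc(CC=C(C)C)c1O | intermediate
5 | 2,4-dihydroxyacetophenone | CC(=O)c1ccc(O)cc1O | starting material
6 | rac-1-(2,4-dihydroxyphenyl)-3-hydroxy-3-[4-hydroxy-3,5-bis(3-methylbut-2-en-1-yl)phenyl]propan-1-one (aldol adduct, not isolated) | CC(C)=CCc1cc(C(O)CC(=O)c2ccc(O)cc2O)cc(CC=C(C)C)c1O | intermediate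
7 | (E)-1-(2,4-dihydroxyphenyl)-3-[4-hydroxy-3,5-bis(3-methylbut-2-en-1-yl)phenyl]prop-2-en-1-one | CC(C)=CCc1cc(/C=C/C(=O)c2ccc(O)cc2O)cc(CC=C(C)C)c1O | intermediate
8 | o-quinone methide: 4-[(E)-3-(2,4-dihydroxyphenyl)-3-oxoprop-1-enyl]-2-(3-methylbut-2-en-1-yl)-6-(3-methylbut-2-en-1-ylidene)cyclohexa-2,4-dien-1-one (not isolated) | O=C1C(=CC=C(C)C)C=C(/C=C/C(=O)c2ccc(O)cc2O)C=C1CC=C(C)C | intermediate
9 | (E)-1-(2,4-dihydroxyphenyl)-3-[2,2-dimethyl-8-(3-methylbut-2-en-1-yl)-2H-chromen-6-yl]prop-2-en-1-one (chromene chalcone, not isolated) | CC(C)=CCc1cc(/C=C/C(=O)c2ccc(O)cc2O)cc2c1OC(C)(C)C=C2 | intermediate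
10 | ent-abyssinone III, (2R)-7-hydroxy-2-[2,2-dimethyl-8-(3-methylbut-2-en-1-yl)-2H-chromen-6-yl]-2,3-dihydro-4H-chromen-4-one | CC(C)=CCc1cc([C@H]2CC(=O)c3ccc(O)cc3O2)cc2c1OC(C)(C)C=C2 | target

**Totals**
Total step count: 3. Longest linear sequence: 3 (from 4-hydroxybenzaldehyde).

**Steps most likely to fail, with fallbacks**

Step 3 (highest risk). The acid may be too weak to cyclise the hydrogen-bonded 2'-hydroxychalcone at a useful rate. The ring closure is also reversible, so ee can erode near equilibrium, and the level of induction is unproven. The fallback sets out from 7 and returns at 10. DDQ (1.05 equiv, PhMe, 60 °C) followed in the same flask by NaOAc in EtOH at reflux still closes both rings in one operation, through 9, and gives racemic abyssinone III F4. The racemate is then resolved kinetically by asymmetric transfer hydrogenation with [Cp*RhCl((S,S)-TsDPEN)] (1 mol%) and HCO2H/Et3N (5:2) in EtOAc at rt, stopped near 55% conversion. The (2S)-ketone is reduced to the cis-flavanol (2S,4S)-2-[2,2-dimethyl-8-(3-methylbut-2-en-1-yl)-2H-chromen-6-yl]-3,4-dihydro-2H-chromene-4,7-diol F5. The unreacted (2R)-ketone 10 is recovered by chromatography (at most about 45%). The catalyst antipode is assigned by analogy with aryl ketone reductions and is swapped if the wrong enantiomer is retained.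

Step 1. Phenoxide C-alkylation gives a mixture of O-prenyl ether, mono- and di-C-prenylated aldehyde, and the yield of 4 is low. The fallback sets out from 1 and returns at 4. Bromination (Br2, 2.1 equiv, AcOH, rt) gives 3,5-dibromo-4-hydroxybenzaldehyde F1. A double Stille coupling with tributyl(3-methylbut-2-en-1-yl)stannane (2.4 equiv, Pd(PPh3)4 5 mol%, DMF, 100 °C) then places both prenyl groups at the halogen-defined positions.

Step 2. The para-phenoxide of 4 deactivates the aldehyde, so the unprotected condensation may be slow and low-yielding. The fallback sets out from 4 and returns at 7. The phenol is masked (NaH, MOMCl, THF, 0 °C) as 4-(methoxymethoxy)-3,5-bis(3-methylbut-2-en-1-yl)benzaldehyde F2. Claisen–Schmidt condensation with 5 (KOH, EtOH, rt) gives (E)-1-(2,4-dihydroxyphenyl)-3-[4-(methoxymethoxy)-3,5-bis(3-methylbut-2-en-1-yl)phenyl]prop-2-en-1-one F3. Treatment with 3 M HCl in MeOH at rt removes the MOM group, kept mild so the freed phenol does not add to the prenyl groups.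

**Further compounds**
F1 | step 1 | 3,5-dibromo-4-hydroxybenzaldehyde | O=Cc1cc(Br)c(O)c(Br)c1
F2 | step 2 | 4-(methoxymethoxy)-3,5-bis(3-methylbut-2-en-1-yl)benzaldehyde | COCOc1c(CC=C(C)C)cc(C=O)cc1CC=C(C)C
F3 | step 2 | (E)-1-(2,4-dihydroxyphenyl)-3-[4-(methoxymethoxy)-3,5-bis(3-methylbut-2-en-1-yl)phenyl]prop-2-en-1-one | COCOc1c(CC=C(C)C)cc(/C=C/C(=O)c2ccc(O)cc2O)cc1CC=C(C)C
F4 | step 3 | racemic abyssinone III, rac-7-hydroxy-2-[2,2-dimethyl-8-(3-methylbut-2-en-1-yl)-2H-chromen-6-yl]-2,3-dihydro-4H-chromen-4-one | CC(C)=CCc1cc(C2CC(=O)c3ccc(O)cc3O2)cc2c1OC(C)(C)C=C2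
F5 | step 3 | (2S,4S)-2-[2,2-dimethyl-8-(3-methylbut-2-en-1-yl)-2H-chromen-6-yl]-3,4-dihydro-2H-chromene-4,7-diol | CC(C)=CCc1cc([C@@H]2C[C@H](O)c3ccc(O)cc3O2)cc2c1OC(C)(C)C=C2
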